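Both halves are 2,3-seco-8,13-epoxylabdanes that differ at C13; half A carries the vinyl group, half B the esterified diol. Everything rests on disconnecting the C5–C10 bond of the cyclohexane (ring B) of half A: because ring A is absent, the quaternary C10 and its neighbour C5 carry open-chain arms. With the tetrahydropyran (ring C: O, C8, C9, C11–C13) already in place, iron-hydride hydrogen-atom transfer to a 1,1-disubstituted olefin on C9 gives the tertiary C10 radical, which closes ring B by 6-exo-trig addition to a C5=C4 enoate tethered to C8 and sets C10 and C5 in one operation. The precursor is a monocyclic tetrahydropyran.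

Key step: step 20

Remark: atom labels follow labdane numbering within each half (ring C = O, C8, C9, C11, C12, C13; ring B = C5–C10; C14/C15 on C13; arms C1–C2 on C10 and C4–C3 on C5; C16, C17, C20 are the methyls on C13, C8, C10); TBS = tert-butyldimethylsilyl, TBDPS = tert-butyldiphenylsilyl, TMSE = 2-(trimethylsilyl)ethyl.

Step 1
Reactants: 1 3-bromobut-3-en-1-ol
Product: 2 tert-butyl[(3-bromobut-3-en-1-yl)oxy]diphenylsilane
Conditions: TBDPSCl, imidazole, DMF, rt
Reagents that add atoms: tert-butyl(chloro)diphenylsilane, CC(C)(C)[Si](Cl)(c1ccccc1)c1ccccc1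
Why: Silyl ether formation at the primary alcohol gives an ether that should survive the organometallic, radical and enolate steps and fall to fluoride at the end.

Step 2
Reactants: 3 2-bromopropanoyl bromide; 4 2-(trimethylsilyl)ethanol
Product: 5 2-(trimethylsilyl)ethyl 2-bromopropanoate (racemic)
Conditions: pyridine, CH2Cl2, 0 °C to rt
Reagents that add atoms: none
Why: Acylation of the alcohol by the acyl bromide (esterification) should be much faster than substitution at the secondary bromide.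

Step 3
Reactants: 5 2-(trimethylsilyl)ethyl 2-bromopropanoate
Product: 7 2-(trimethylsilyl)ethyl 2-(triphenyl-λ5-phosphanylidene)propanoate, via phosphonium bromide 6 (not isolated)
Conditions: PPh3, toluene, 90 °C; then aq. NaOH, CH2Cl2, rt
Reagents that add atoms: triphenylphosphine, c1ccc(cc1)P(c1ccccc1)c1ccccc1
Why: SN2 quaternisation of the phosphine by the α-bromo ester and deprotonation of the acidic salt should give the stabilised ylide (Wittig reagent synthesis).

Step 4
Reactants: 8 nerol, (2Z)-3,7-dimethylocta-2,6-dien-1-ol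
Product: 9 tert-butyl{[(2Z)-3,7-dimethylocta-2,6-dien-1-yl]oxy}dimethylsilane
Conditions: TBSCl, imidazole, DMF, rt
Reagents that add atoms: tert-butyl(chloro)dimethylsilane, CC(C)(C)[Si](C)(C)Cl
Why: Silyl ether formation masks the C15 allylic alcohol so that only the alcohol made in step 5 directs the first epoxidation.

Step 5
Reactants: 9 neryl TBS ether
Product: 10 (2E,6Z)-8-[(tert-butyldimethylsilyl)oxy]-2,6-dimethylocta-2,6-dien-1-ol
Conditions: SeO2 (0.3 equiv), tBuOOH, salicylic acid (cat.), CH2Cl2, 0 °C to rt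
Reagents that add atoms: tert-butyl hydroperoxide, CC(C)(C)OO
Why: Riley allylic oxidation (ene reaction, then [2,3]-shift) should select the (E)-methyl group of the electron-rich terminal trisubstituted olefin, so the new CH2OH (C7) lies trans to the chain.

Step 6
Reactants: 10 (2E,6Z)-allylic alcohol
Product: 11 {(2S,3S)-3-[(3Z)-5-[(tert-butyldimethylsilyl)oxy]-3-methylpent-3-en-1-yl]-2-methyloxiran-2-yl}methanol
Conditions: Ti(OiPr)4 (cat.), L-(+)-diethyl tartrate (cat.), tBuOOH, 4 Å molecular sieves, CH2Cl2, −20 °C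
Reagents that add atoms: tert-butyl hydroperoxide, CC(C)(C)OO
Why: Sharpless asymmetric epoxidation acts only on the free allylic alcohol; L-(+)-tartrate should deliver oxygen to the face that gives the (2S,3S)-epoxide, fixing C8 and, after inversion in step 7, C9.

Step 7
Reactants: 11 epoxy alcohol; 2 alkenyl bromide
Product: 13 (2R,3S,6Z)-8-[(tert-butyldimethylsilyl)oxy]-3-{4-[(tert-butyldiphenylsilyl)oxy]but-1-en-2-yl}-2,6-dimethyloct-6-ene-1,2-diol, via alkenylmagnesium bromide 12 (not isolated)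
Conditions: 2 (3.5 equiv), Mg, THF, 50 °C; then 11, CuI (15 mol %), THF, −30 to 0 °C; aq. NH4Cl
Reagents that add atoms: none
Why: Copper-catalysed SN2 opening of the 2-methyl-2,3-epoxy alcohol can occur only at the non-quaternary epoxide carbon C9, with inversion, which sets C9 (S) beside the C8 tertiary alcohol and installs the C10 olefin.

Step 8
Reactants: 13 1,2-diol
Product: 15 terminal epoxide (8R,9S): 2-methyl-2-substituted oxirane closed between O8 and C7, via primary tosylate 14 (not isolated)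
Conditions: TsCl, Et3N, Bu2SnO (cat.), CH2Cl2, rt; then K2CO3, MeOH, rt
Reagents that add atoms: 4-methylbenzenesulfonyl chloride, Cc1ccc(cc1)S(Cl)(=O)=O
Why: Tin-catalysed regioselective sulfonylation of the primary hydroxyl and Williamson-type closure by the tertiary alkoxide should give the epoxide without breaking a bond to C8.

Step 9
Reactants: 15 terminal epoxide
Product: 17 (4S,5S,8Z)-10-[(tert-butyldimethylsilyl)oxy]-5-{4-[(tert-butyldiphenylsilyl)oxy]but-1-en-2-yl}-4-hydroxy-4,8-dimethyldec-8-enenitrile, via cyanomethyllithium 16 (not isolated)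
Conditions: CH3CN, nBuLi, THF, −78 °C; then 15, −78 °C to rt; aq. NH4Cl
Reagents that add atoms: acetonitrile, CC#N
Why: The small cyanomethyl anion should open the 2,2-disubstituted epoxide at its CH2 terminus (SN2), adding C6 and C5 and returning the C8 tertiary alcohol.

Step 10
Reactants: 17 hydroxy nitrile
Product: 19 γ-lactol (5-methyltetrahydrofuran-2-ol closed between O8 and C5, anomers; 8S,9S) with free (Z)-allylic alcohol at C15, via silyl lactol 18 (not isolated)
Conditions: iBu2AlH, CH2Cl2, −78 °C; then 1 M aq. HCl, THF, 0 °C to rt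
Reagents that add atoms: water, O
Why: Partial reduction of the nitrile to the aldimine and hydrolysis give the aldehyde, which should close onto O8 as the five-membered lactol while the same acidic work-up cleaves the primary allylic TBS ether and spares the TBDPS ether.

Step 11
Reactants: 19 lactol; 7 ylide
Product: 20 2-(trimethylsilyl)ethyl (2E,6S,7S,10Z)-7-{4-[(tert-butyldiphenylsilyl)oxy]but-1-en-2-yl}-6,12-dihydroxy-2,6,10-trimethyldodeca-2,10-dienoate
Conditions: 7, toluene, 90 °C
Reagents that add atoms: none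
Why: Wittig olefination of the lactol through its open hydroxy-aldehyde form with the α-branched stabilised ylide should give the (E)-2-methyl-enoate and free the C8 hydroxyl.

Step 12
Reactants: 20 diene diol
Product: 22 2-(trimethylsilyl)ethyl (2E)-5-[(2S,3S,6R)-3-{4-[(tert-butyldiphenylsilyl)oxy]but-1-en-2-yl}-6-[(1R)-1,2-dihydroxyethyl]-2,6-dimethyloxan-2-yl]-2-methylpent-2-enoate, via epoxy alcohol 21 (not isolated)
Conditions: Ti(OiPr)4, D-(−)-diethyl tartrate, tBuOOH, 4 Å molecular sieves, CH2Cl2, −20 °C; then camphorsulfonic acid (cat.), CH2Cl2, 0 °C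
Reagents that add atoms: tert-butyl hydroperoxide, CC(C)(C)OO
Why: Sharpless asymmetric epoxidation of the (Z)-allylic alcohol with D-(−)-tartrate should give the (13S,14R)-epoxide, which the C8 hydroxyl opens 6-exo at the tertiary carbon C13 with inversion, closing ring C of half B and setting C13 (R) and C14 (R).

Step 13
Reactants: 22 B-series pyran diol
Product: 23 B-series acetonide: as 22 with the 14,15-diol as (4R)-2,2-dimethyl-1,3-dioxolan-4-yl
Conditions: 2,2-dimethoxypropane, pyridinium p-toluenesulfonate (cat.), CH2Cl2, rt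
Reagents that add atoms: 2,2-dimethoxypropane, COC(C)(C)OC
Why: Acid-catalysed transketalisation protects the diol for the radical and enolate steps.

Step 14
Reactants: 23 B-series acetonide
Product: 24 ring-B-closed half B (5R,8S,9S,10R,13R,14R; C4 epimers): octahydrochromene with C10 bearing CH3 and CH2CH2OTBDPS, C5 bearing CH(CH3)CO2TMSE, C13 bearing CH3 and the dioxolanyl group
Conditions: Fe(acac)3, PhSiH3, EtOH/ethylene glycol, 60 °C, 0.01 M
Reagents that add atoms: none
Why: Iron-hydride hydrogen-atom transfer to the 1,1-disubstituted olefin and 6-exo-trig Giese cyclisation of the tertiary C10 radical onto the enoate (MHAT reductive olefin coupling) should close ring B of half B through a chair trans-fused to ring C, with the C10 methyl axial and the C5 arm equatorial.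

Step 15
Reactants: 24 ester
Product: 26 methylated half B (5S,8S,9S,10R,13R,14R): as 24 with C5 bearing C(CH3)2CO2TMSE, via lithium enolate 25 (not isolated)
Conditions: LiN(iPr)2, THF, −78 °C; then CH3I, DMPU, −78 to −20 °C
Reagents that add atoms: iodomethane, CI
Why: Deprotonation at the only acidic C–H and C-methylation of the ester enolate (enolate alkylation) should create the C4 gem-dimethyl quaternary carbon and erase the C4 stereocentre.

Step 16
Reactants: 26 acetonide
Product: 27 half-B 14,15-diol (5S,8S,9S,10R,13R,14R)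
Conditions: AcOH/H2O/THF (3:1:1), 45 °C
Reagents that add atoms: none
Why: Mild acid hydrolysis of the acetonide should leave the TBDPS ether and the hindered TMSE ester intact.

Step 17
Reactants: 27 diol
Product: 29 half-B 14,15-epoxide (5S,8S,9S,10R,13R,14R), via primary tosylate 28 (not isolated)
Conditions: TsCl, Et3N, Bu2SnO (cat.), CH2Cl2, rt; then K2CO3, MeOH, rt
Reagents that add atoms: 4-methylbenzenesulfonyl chloride, Cc1ccc(cc1)S(Cl)(=O)=O
Why: Selective sulfonylation of the primary C15 hydroxyl and closure by O14 should give the epoxide with retention at C14, since no bond to C14 is broken.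

Step 18
Reactants: 20 diene diol
Product: 31 2-(trimethylsilyl)ethyl (2E)-5-[(2S,3S,6S)-3-{4-[(tert-butyldiphenylsilyl)oxy]but-1-en-2-yl}-6-[(1S)-1,2-dihydroxyethyl]-2,6-dimethyloxan-2-yl]-2-methylpent-2-enoate, via epoxy alcohol 30 (not isolated)
Conditions: Ti(OiPr)4, L-(+)-diethyl tartrate, tBuOOH, 4 Å molecular sieves, CH2Cl2, −20 °C; then camphorsulfonic acid (cat.), CH2Cl2, 0 °C
Reagents that add atoms: tert-butyl hydroperoxide, CC(C)(C)OO
Why: The same Sharpless epoxidation with L-(+)-tartrate should give the diastereomeric (13R,14S)-epoxide, and 6-exo opening by O8 with inversion at C13 closes ring C of half A with C13 (S), the epimer needed for the vinyl half.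

Step 19
Reactants: 31 A-series pyran diol
Product: 32 A-series acetonide: as 31 with the 14,15-diol as (4S)-2,2-dimethyl-1,3-dioxolan-4-yl
Conditions: 2,2-dimethoxypropane, pyridinium p-toluenesulfonate (cat.), CH2Cl2, rt
Reagents that add atoms: 2,2-dimethoxypropane, COC(C)(C)OC
Why: Transketalisation masks the diol, so no second olefin or free hydroxyl is present in the key step.

Step 20
Reactants: 32 A-series acetonide
Product: 33 ring-B-closed half A (5R,8S,9S,10R,13S,14S; C4 epimers): octahydrochromene with C10 bearing CH3 and CH2CH2OTBDPS, C5 bearing CH(CH3)CO2TMSE, C13 bearing CH3 and the dioxolanyl group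
Conditions: Fe(acac)3, PhSiH3, EtOH/ethylene glycol, 60 °C, 0.01 M
Reagents that add atoms: none
Why: Hydrogen-atom transfer from an iron hydride (from Fe(acac)3 and PhSiH3) to the terminal CH2 of the 1,1-disubstituted olefin gives the tertiary C10 radical, which adds to C5 of the (E)-enoate; the C4 α-ester radical is then reduced and protonated (MHAT-initiated Giese cyclisation, the intramolecular form of the iron-mediated reductive olefin coupling). Ring B closes in 6-exo-trig mode through a chair-like transition state trans-fused to the existing tetrahydropyran, whose C8 and C9 centres (C8 methyl axial, H9 axial) fix the fold; this is the last ring of the skeleton to be closed. C10 is controlled by allylic strain in the radical: the larger CH2CH2OSi arm eclipses H9 and ends equatorial, so the new methyl ends axial, syn to the C8 methyl. C5 is controlled by the acceptor chain lying equatorial, which places H5 anti to the C10 methyl. The step needs hydrogen-atom transfer to the electron-rich olefin and not to the enoate, which the polarity of the iron hydride should secure, and cyclisation faster than quenching or 1,5-hydrogen shift, which high dilution, the nucleophilic-radical/electron-poor-acceptor match and the quaternary C8 in the tether should secure. The C4 centre is irrelevant because step 21 makes it quaternary, and a minor C10 epimer should be separable by chromatography.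

Step 21
Reactants: 33 ester
Product: 35 methylated half A (5S,8S,9S,10R,13S,14S): as 33 with C5 bearing C(CH3)2CO2TMSE, via lithium enolate 34 (not isolated)
Conditions: LiN(iPr)2, THF, −78 °C; then CH3I, DMPU, −78 to −20 °C
Reagents that add atoms: iodomethane, CI
Why: Enolate alkylation at the only acidic position should install the second C4 methyl group.

Step 22
Reactants: 35 acetonide
Product: 36 half-A 14,15-diol (5S,8S,9S,10R,13S,14S)
Conditions: AcOH/H2O/THF (3:1:1), 45 °C
Reagents that add atoms: none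
Why: Mild acid hydrolysis of the acetonide should spare the TBDPS ether and the TMSE ester.

Step 23
Reactants: 36 diol
Product: 37 half-A vinyl compound (5S,8S,9S,10R,13S): C13 bears CH3 and CH=CH2, C2 is OTBDPS, C3 is the TMSE ester
Conditions: PPh3, I2, imidazole, toluene, 110 °C
Reagents that add atoms: none
Why: Garegg–Samuelsson olefination turns the primary hydroxyl into the iodide and the secondary one into an oxyphosphonium group, and reductive elimination should give the C14=C15 vinyl group without touching C13.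

Step 24
Reactants: 37 silyl ether ester
Product: 38 half-A hydroxy acid (5S,8S,9S,10R,13S): C2 is CH2OH, C3 is CO2H
Conditions: Bu4NF, THF, rt; aq. NH4Cl
Reagents that add atoms: none
Why: Fluoride should cleave the silyl ether and fragment the TMSE ester (β-elimination) in one operation.

Step 25
Reactants: 38 half-A hydroxy acid; 29 half-B epoxide
Product: 39 A–B ester: C3 carboxyl of half A esterified with O15 of half B, C14′ hydroxyl free (R), C2 is CH2OH, C2′ is OTBDPS, C3′ is the TMSE ester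
Conditions: Cs2CO3 (0.3 equiv), DMF, 80 °C
Reagents that add atoms: none
Why: The carboxylate of the hindered acid should open the terminal epoxide at the primary carbon C15 (SN2, O-alkylation of a carboxylate), which forms the ester without attack at a hindered carbonyl and leaves C14′ untouched.

Step 26
Reactants: 39 protected A–B ester
Product: 40 A–B ester with C2 CH2OH, C2′ CH2OH, C3′ CO2H and C14′ OH free
Conditions: Bu4NF, THF, rt; aq. NH4Cl
Reagents that add atoms: none
Why: Fluoride removes the TBDPS ether and the TMSE ester of half B, while the hindered inter-unit ester should be inert.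

Step 27
Reactants: 40 diol acid
Product: 41 CNP0107285.2
Conditions: TEMPO (cat.), PhI(OAc)2, MeCN/aq. pH 7 buffer, rt
Reagents that add atoms: water, O
Why: Nitroxyl-catalysed oxidation should take the two unhindered primary alcohols through their aldehyde hydrates to the acids and spare the hindered secondary C14′ hydroxyl and the vinyl group.

Compound list
1 | 3-bromobut-3-en-1-ol | C=C(Br)CCO | starting material
2 | tert-butyl[(3-bromobut-3-en-1-yl)oxy]diphenylsilane | C=C(Br)CCO[Si](c1ccccc1)(c1ccccc1)C(C)(C)C | intermediate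
3 | 2-bromopropanoyl bromide | CC(Br)C(Br)=O | starting material
4 | 2-(trimethylsilyl)ethanol | C[Si](C)(C)CCO | starting material
5 | 2-(trimethylsilyl)ethyl 2-bromopropanoate | CC(Br)C(=O)OCC[Si](C)(C)C | intermediate
6 | {1-oxo-1-[2-(trimethylsilyl)ethoxy]propan-2-yl}triphenylphosphonium bromide | CC(C(=O)OCC[Si](C)(C)C)[P+](c1ccccc1)(c1ccccc1)c1ccccc1.[Br-] | intermediate (not isolated)
7 | 2-(trimethylsilyl)ethyl 2-(triphenyl-λ5-phosphanylidene)propanoate | CC(C(=O)OCC[Si](C)(C)C)=P(c1ccccc1)(c1ccccc1)c1ccccc1 | intermediate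
8 | nerol | CC(C)=CCC/C(C)=C\CO | starting material
9 | neryl TBS ether | CC(C)=CCC/C(C)=C\CO[Si](C)(C)C(C)(C)C | intermediate
10 | (2E,6Z)-8-[(tert-butyldimethylsilyl)oxy]-2,6-dimethylocta-2,6-dien-1-ol | OC/C(C)=C/CC/C(C)=C\CO[Si](C)(C)C(C)(C)C | intermediate
11 | (2S,3S)-epoxy alcohol (8S,9S) | CC(C)(C)[Si](C)(C)OC/C=C(C)\CC[C@@H]1O[C@@]1(C)CO | intermediate
12 | {4-[(tert-butyldiphenylsilyl)oxy]but-1-en-2-yl}magnesium bromide | C=C([Mg]Br)CCO[Si](c1ccccc1)(c1ccccc1)C(C)(C)C | intermediate (not isolated)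
13 | (2R,3S,6Z)-1,2-diol (8R,9S) | CC(C)(C)[Si](C)(C)OC/C=C(C)\CC[C@H]([C@@](C)(O)CO)C(=C)CCO[Si](c1ccccc1)(c1ccccc1)C(C)(C)C | intermediate
14 | primary tosylate of 13 | CC(C)(C)[Si](C)(C)OC/C=C(C)\CC[C@H]([C@@](C)(O)COS(=O)(=O)c1ccc(C)cc1)C(=C)CCO[Si](c1ccccc1)(c1ccccc1)C(C)(C)C | intermediate (not isolated)
15 | terminal epoxide (8R,9S) | CC(C)(C)[Si](C)(C)OC/C=C(C)\CC[C@H]([C@]1(C)CO1)C(=C)CCO[Si](c1ccccc1)(c1ccccc1)C(C)(C)C | intermediate
16 | cyanomethyllithium | [Li]CC#N | intermediate (not isolated)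
17 | (4S,5S,8Z)-hydroxy nitrile | CC(C)(C)[Si](C)(C)OC/C=C(C)\CC[C@H]([C@@](C)(O)CCC#N)C(=C)CCO[Si](c1ccccc1)(c1ccccc1)C(C)(C)C | intermediate
18 | silyl lactol (C15–OTBS) | CC(C)(C)[Si](C)(C)OC/C=C(C)\CC[C@H]([C@]1(C)CCC(O)O1)C(=C)CCO[Si](c1ccccc1)(c1ccccc1)C(C)(C)C | intermediate (not isolated)
19 | lactol with free allylic alcohol (8S,9S) | OC/C=C(C)\CC[C@H]([C@]1(C)CCC(O)O1)C(=C)CCO[Si](c1ccccc1)(c1ccccc1)C(C)(C)C | intermediate
20 | TMSE (2E,6S,7S,10Z)-dienoate diol | OC/C=C(C)\CC[C@H]([C@@](C)(O)CC/C=C(\C)C(=O)OCC[Si](C)(C)C)C(=C)CCO[Si](c1ccccc1)(c1ccccc1)C(C)(C)C | intermediate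
21 | B-series (13S,14R)-epoxy alcohol | OC[C@H]1O[C@@]1(C)CC[C@H]([C@@](C)(O)CC/C=C(\C)C(=O)OCC[Si](C)(C)C)C(=C)CCO[Si](c1ccccc1)(c1ccccc1)C(C)(C)C | intermediate (not isolated)
22 | B-series pyran diol (8S,9S,13R,14R) | OC[C@@H](O)[C@@]1(C)CC[C@@H](C(=C)CCO[Si](c2ccccc2)(c2ccccc2)C(C)(C)C)[C@](C)(CC/C=C(\C)C(=O)OCC[Si](C)(C)C)O1 | intermediate
23 | B-series acetonide | CC1(C)OC[C@@H](O1)[C@@]2(C)CC[C@@H](C(=C)CCO[Si](c3ccccc3)(c3ccccc3)C(C)(C)C)[C@](C)(CC/C=C(\C)C(=O)OCC[Si](C)(C)C)O2 | intermediate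
24 | ring-B-closed half B (5R,8S,9S,10R,13R,14R; C4 epimers) | CC1(C)OC[C@@H](O1)[C@@]2(C)CC[C@H]3[C@](C)(CCO[Si](c4ccccc4)(c4ccccc4)C(C)(C)C)[C@@H](C(C)C(=O)OCC[Si](C)(C)C)CC[C@]3(C)O2 | intermediate
25 | lithium enolate of 24 | CC1(C)OC[C@@H](O1)[C@@]2(C)CC[C@H]3[C@](C)(CCO[Si](c4ccccc4)(c4ccccc4)C(C)(C)C)[C@@H](C(C)=C(O[Li])OCC[Si](C)(C)C)CC[C@]3(C)O2 | intermediate (not isolated)
26 | methylated half B | CC1(C)OC[C@@H](O1)[C@@]2(C)CC[C@H]3[C@](C)(CCO[Si](c4ccccc4)(c4ccccc4)C(C)(C)C)[C@@H](C(C)(C)C(=O)OCC[Si](C)(C)C)CC[C@]3(C)O2 | intermediate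
27 | half-B 14,15-diol | OC[C@@H](O)[C@@]1(C)CC[C@H]2[C@](C)(CCO[Si](c3ccccc3)(c3ccccc3)C(C)(C)C)[C@@H](C(C)(C)C(=O)OCC[Si](C)(C)C)CC[C@]2(C)O1 | intermediate
28 | half-B primary tosylate | Cc1ccc(cc1)S(=O)(=O)OC[C@@H](O)[C@@]1(C)CC[C@H]2[C@](C)(CCO[Si](c3ccccc3)(c3ccccc3)C(C)(C)C)[C@@H](C(C)(C)C(=O)OCC[Si](C)(C)C)CC[C@]2(C)O1 | intermediate (not isolated)
29 | half-B 14,15-epoxide (14R) | C1O[C@H]1[C@@]2(C)CC[C@H]3[C@](C)(CCO[Si](c4ccccc4)(c4ccccc4)C(C)(C)C)[C@@H](C(C)(C)C(=O)OCC[Si](C)(C)C)CC[C@]3(C)O2 | intermediate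
30 | A-series (13R,14S)-epoxy alcohol | OC[C@@H]1O[C@]1(C)CC[C@H]([C@@](C)(O)CC/C=C(\C)C(=O)OCC[Si](C)(C)C)C(=C)CCO[Si](c1ccccc1)(c1ccccc1)C(C)(C)C | intermediate (not isolated)
31 | A-series pyran diol (8S,9S,13S,14S) | OC[C@H](O)[C@]1(C)CC[C@@H](C(=C)CCO[Si](c2ccccc2)(c2ccccc2)C(C)(C)C)[C@](C)(CC/C=C(\C)C(=O)OCC[Si](C)(C)C)O1 | intermediate
32 | A-series acetonide | CC1(C)OC[C@H](O1)[C@]2(C)CC[C@@H](C(=C)CCO[Si](c3ccccc3)(c3ccccc3)C(C)(C)C)[C@](C)(CC/C=C(\C)C(=O)OCC[Si](C)(C)C)O2 | intermediate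
33 | ring-B-closed half A (5R,8S,9S,10R,13S,14S; C4 epimers) | CC1(C)OC[C@H](O1)[C@]2(C)CC[C@H]3[C@](C)(CCO[Si](c4ccccc4)(c4ccccc4)C(C)(C)C)[C@@H](C(C)C(=O)OCC[Si](C)(C)C)CC[C@]3(C)O2 | intermediate
34 | lithium enolate of 33 | CC1(C)OC[C@H](O1)[C@]2(C)CC[C@H]3[C@](C)(CCO[Si](c4ccccc4)(c4ccccc4)C(C)(C)C)[C@@H](C(C)=C(O[Li])OCC[Si](C)(C)C)CC[C@]3(C)O2 | intermediate (not isolated)
35 | methylated half A | CC1(C)OC[C@H](O1)[C@]2(C)CC[C@H]3[C@](C)(CCO[Si](c4ccccc4)(c4ccccc4)C(C)(C)C)[C@@H](C(C)(C)C(=O)OCC[Si](C)(C)C)CC[C@]3(C)O2 | intermediate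
36 | half-A 14,15-diol | OC[C@H](O)[C@]1(C)CC[C@H]2[C@](C)(CCO[Si](c3ccccc3)(c3ccccc3)C(C)(C)C)[C@@H](C(C)(C)C(=O)OCC[Si](C)(C)C)CC[C@]2(C)O1 | intermediate
37 | half-A vinyl compound | C=C[C@]1(C)CC[C@H]2[C@](C)(CCO[Si](c3ccccc3)(c3ccccc3)C(C)(C)C)[C@@H](C(C)(C)C(=O)OCC[Si](C)(C)C)CC[C@]2(C)O1 | intermediate
38 | half-A hydroxy acid | C=C[C@]1(C)CC[C@H]2[C@](C)(CCO)[C@@H](C(C)(C)C(=O)O)CC[C@]2(C)O1 | intermediate
39 | protected A–B ester | C=C[C@]1(C)CC[C@H]2[C@](C)(CCO)[C@@H](C(C)(C)C(=O)OC[C@@H](O)[C@@]3(C)CC[C@H]4[C@](C)(CCO[Si](c5ccccc5)(c5ccccc5)C(C)(C)C)[C@@H](C(C)(C)C(=O)OCC[Si](C)(C)C)CC[C@]4(C)O3)CC[C@]2(C)O1 | intermediate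
40 | A–B ester diol acid | C=C[C@]1(C)CC[C@H]2[C@](C)(CCO)[C@@H](C(C)(C)C(=O)OC[C@@H](O)[C@@]3(C)CC[C@H]4[C@](C)(CCO)[C@@H](C(C)(C)C(=O)O)CC[C@]4(C)O3)CC[C@]2(C)O1 | intermediate
41 | CNP0107285.2 | C=C[C@]1(C)CC[C@H]2[C@](C)(CC(=O)O)[C@@H](C(C)(C)C(=O)OC[C@@H](O)[C@@]3(C)CC[C@H]4[C@](C)(CC(=O)O)[C@@H](C(C)(C)C(=O)O)CC[C@]4(C)O3)CC[C@]2(C)O1 | target

Total step count: 27. Longest linear sequence: 18 steps (steps 4–11, 18–24, 25–27).

Steps most likely to fail

Step 20 (key cyclisation). The tertiary radical may be quenched before it closes the ring, leaving a hydrogenated or isomerised olefin; the hydride may attack the enoate; or facial selectivity at C10 may be modest. The fallback makes the same radical without a metal hydride. It sets out from 32: Markovnikov oxymercuration–demercuration (Hg(OAc)2, THF/H2O; then NaBH4, NaOH) should give the C10 tertiary alcohol F1. Acylation with methyl chlorooxoacetate (Et3N, DMAP, CH2Cl2) gives the methyl oxalate F2, and half-saponification (CsOH, THF/H2O) the caesium oxalate F3. Visible-light photoredox decarboxylation (Ir[dF(CF3)ppy]2(dtbbpy)PF6, blue light, DME/DMF, H2O, rt) should release the tertiary C10 radical, which undergoes the same 6-exo Giese closure at room temperature and returns to 33.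

Step 21 (quaternisation of C4). Alkylation of the congested tetrasubstituted enolate may be slow, so that proton return or O-alkylation takes over. The fallback replaces SN2 alkylation by a one-carbon insertion. It sets out from 33: the enolate is trapped as the trimethylsilyl ketene acetal F4 (LiN(iPr)2, Me3SiCl, THF, −78 °C). Simmons–Smith cyclopropanation (Et2Zn, CH2I2, CH2Cl2, 0 °C) gives the siloxycyclopropane F5. Acid-induced ring opening (TsOH, wet THF) with cleavage of the C3–CH2 bond turns the added CH2 into the second C4 methyl group and returns to 35.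

Step 25 (union of the halves). Opening of the epoxide by the carboxylate of the neopentyl-type acid may be too slow, so that the epoxide is lost to rearrangement or to the C2 hydroxyl. The fallback uses a more electrophilic partner. It sets out from diol 27: SOCl2 and Et3N (CH2Cl2, 0 °C) give the cyclic sulfite F6, and oxidation (RuCl3 cat., NaIO4, MeCN/H2O) the cyclic sulfate F7. The caesium carboxylate of 38 (Cs2CO3, DMF, rt) should attack the primary carbon C15 to give the sulfate monoester F8. Hydrolysis of the sulfate ester (H2SO4 cat., THF/H2O) returns to 39 with C14′ unchanged.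

Further compounds
F1 | step 20 | C10 tertiary alcohol from 32 (C10 epimers) | CC1(C)OC[C@H](O1)[C@]2(C)CC[C@@H](C(C)(O)CCO[Si](c3ccccc3)(c3ccccc3)C(C)(C)C)[C@](C)(CC/C=C(\C)C(=O)OCC[Si](C)(C)C)O2
F2 | step 20 | methyl oxalate of F1 | CC1(C)OC[C@H](O1)[C@]2(C)CC[C@@H](C(C)(OC(=O)C(=O)OC)CCO[Si](c3ccccc3)(c3ccccc3)C(C)(C)C)[C@](C)(CC/C=C(\C)C(=O)OCC[Si](C)(C)C)O2
F3 | step 20 | caesium oxalate of F1 | CC1(C)OC[C@H](O1)[C@]2(C)CC[C@@H](C(C)(OC(=O)C(=O)[O-])CCO[Si](c3ccccc3)(c3ccccc3)C(C)(C)C)[C@](C)(CC/C=C(\C)C(=O)OCC[Si](C)(C)C)O2.[Cs+]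
F4 | step 21 | trimethylsilyl ketene acetal of 33 | CC1(C)OC[C@H](O1)[C@]2(C)CC[C@H]3[C@](C)(CCO[Si](c4ccccc4)(c4ccccc4)C(C)(C)C)[C@@H](C(C)=C(O[Si](C)(C)C)OCC[Si](C)(C)C)CC[C@]3(C)O2
F5 | step 21 | siloxycyclopropane from F4 | CC1(C)OC[C@H](O1)[C@]2(C)CC[C@H]3[C@](C)(CCO[Si](c4ccccc4)(c4ccccc4)C(C)(C)C)[C@@H](C5(C)CC5(O[Si](C)(C)C)OCC[Si](C)(C)C)CC[C@]3(C)O2
F6 | step 25 | cyclic sulfite of 27 | O=S1OC[C@@H](O1)[C@@]2(C)CC[C@H]3[C@](C)(CCO[Si](c4ccccc4)(c4ccccc4)C(C)(C)C)[C@@H](C(C)(C)C(=O)OCC[Si](C)(C)C)CC[C@]3(C)O2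
F7 | step 25 | cyclic sulfate of 27 | O=S1(=O)OC[C@@H](O1)[C@@]2(C)CC[C@H]3[C@](C)(CCO[Si](c4ccccc4)(c4ccccc4)C(C)(C)C)[C@@H](C(C)(C)C(=O)OCC[Si](C)(C)C)CC[C@]3(C)O2
F8 | step 25 | caesium C14′ sulfate monoester of 39 | C=C[C@]1(C)CC[C@H]2[C@](C)(CCO)[C@@H](C(C)(C)C(=O)OC[C@@H](OS(=O)(=O)[O-])[C@@]3(C)CC[C@H]4[C@](C)(CCO[Si](c5ccccc5)(c5ccccc5)C(C)(C)C)[C@@H](C(C)(C)C(=O)OCC[Si](C)(C)C)CC[C@]4(C)O3)CC[C@]2(C)O1.[Cs+]
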